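**Retrosynthetic overview**
1. The target is ring A–O–ring B–O–ring C. Both aryl–O–ring bonds are cut to a phenoxide plus one shared electrophile, 3-chloro-2-methyl-5-isopropyl-1,4-benzoquinone, by addition–elimination.
2. Ring B is that same quinone after the first coupling and reduction. Its two OH groups are told apart by sterics: TIPS on the open OH, Bn on the crowded OH, TIPS exchanged for Me, then Bn removed.
3. The chloroquinone comes from the hydroxyquinone, which comes from 2-methyl-5-isopropylresorcinol. The resorcinol comes from 5-isopropylresorcinol by methylation through ortho-lithiation.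
4. Key C–C bond: intermolecular Michael addition of dimethyl malonate to (E)-5-methylhex-3-en-2-one, followed in the same pot by Claisen (Dieckmann) ring closure.
5. Only this one carbocycle is built (step 1) and aromatised (step 2), and it supplies both ring B and ring C. Ring A is bought as carvacrol. Assembly order is A–O–B first, then B–O–C.

Assumption: the SMILES holds no stereocentre, no stereogenic double bond and no specified axis, so the target is treated as achiral and needs no enantiocontrol.

**Step 1**
Reactants: 1 (E)-5-methylhex-3-en-2-one; 2 dimethyl malonate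
Product: 4 methyl 2-hydroxy-4-oxo-6-(propan-2-yl)cyclohex-2-ene-1-carboxylate (racemic; enol form of the dioxo ester), via open-chain Michael adduct 3 (not isolated)
Conditions: NaOMe (1.1 equiv), MeOH, reflux, 4 h; then 2 M HCl, 0 °C
Reagents that add atoms: none
Why: The soft malonate anion adds 1,4 to the enone (intermolecular Michael addition, joining the isopropyl-bearing carbon to the malonate carbon), the methyl-ketone enolate of 3 then closes the ring on one ester (Dieckmann-type Claisen condensation) driven by the stable enolate of 4, and the racemic stereocentres are erased in step 2.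

**Step 2**
Reactants: 4 methyl 2-hydroxy-4-oxo-6-(propan-2-yl)cyclohex-2-ene-1-carboxylate
Product: 7 5-(propan-2-yl)benzene-1,3-diol, via resorcylate methyl ester 5 (not isolated), via resorcylic acid 6 (not isolated)
Conditions: Br2 (1.0 equiv), DMF, 0 °C → rt; then 80 °C, 1 h; 160 °C, 10 h
Reagents that add atoms: none
Why: Bromination of the enolised dione and loss of HBr aromatise the ring (halogenation–dehydrohalogenation), bromide then dealkylates the ester by SN2 in hot DMF, and the beta-resorcylic acid decarboxylates thermally.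

**Step 3**
Reactants: 7 5-(propan-2-yl)benzene-1,3-diol
Product: 8 1,3-dimethoxy-5-(propan-2-yl)benzene
Conditions: MeI (2.5 equiv), K2CO3 (3 equiv), acetone, reflux, 12 h
Reagents that add atoms: iodomethane, CI
Why: Exhaustive Williamson ether synthesis on two unhindered phenols installs the two directing groups needed for step 4.

**Step 4**
Reactants: 8 1,3-dimethoxy-5-(propan-2-yl)benzene
Product: 10 1,3-dimethoxy-2-methyl-5-(propan-2-yl)benzene, via aryllithium 9 (not isolated)
Conditions: n-BuLi (1.2 equiv), THF, 0 °C → rt, 2 h; MeI (1.5 equiv), −78 °C → rt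
Reagents that add atoms: iodomethane, CI; n-butyllithium, [Li]CCCC (lithium of 9 only)
Why: Directed ortho-metalation takes place only at the carbon between the two methoxy groups (doubly chelated and most acidic), and the aryllithium is methylated cleanly by MeI.

**Step 5**
Reactants: 10 1,3-dimethoxy-2-methyl-5-(propan-2-yl)benzene
Product: 11 2-methyl-5-(propan-2-yl)benzene-1,3-diol
Conditions: BBr3 (2.5 equiv), CH2Cl2, −78 °C → rt; then H2O
Reagents that add atoms: none
Why: Lewis-acid cleavage of aryl methyl ethers with BBr3 is general, and the molecule carries nothing else that reacts.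

**Step 6**
Reactants: 11 2-methyl-5-(propan-2-yl)benzene-1,3-diol
Product: 12 3-hydroxy-2-methyl-5-(propan-2-yl)cyclohexa-2,5-diene-1,4-dione
Conditions: (KSO3)2NO (2.2 equiv), KH2PO4 buffer (pH 6), H2O/acetone, rt, 2 h; then HCl to pH 2, EtOAc extraction
Reagents that add atoms: dipotassium nitrosodisulfonate, [K+].[K+].[O]N(S(=O)(=O)[O-])S(=O)(=O)[O-] (gives the new carbonyl oxygen)
Why: The Teuber oxidation converts a phenol with a free para position into the p-quinone, and because the two free ring positions of 11 are equivalent by symmetry only one hydroxyquinone can form.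

**Step 7**
Reactants: 12 3-hydroxy-2-methyl-5-(propan-2-yl)cyclohexa-2,5-diene-1,4-dione
Product: 13 3-chloro-2-methyl-5-(propan-2-yl)cyclohexa-2,5-diene-1,4-dione
Conditions: (COCl)2 (1.5 equiv), DMF (0.1 equiv), CH2Cl2, 0 °C → rt
Reagents that add atoms: oxalyl chloride, O=C(Cl)C(=O)Cl (gives the chlorine)
Why: The hydroxyquinone is a vinylogous carboxylic acid, so Vilsmeier-type activation of its oxygen followed by chloride addition–elimination gives the vinylogous acid chloride, with the p-quinone as the thermodynamic product.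

**Step 8**
Reactants: 14 carvacrol (2-methyl-5-(propan-2-yl)phenol)
Product: 15 2-methoxy-1-methyl-4-(propan-2-yl)benzene
Conditions: MeI (1.5 equiv), K2CO3 (2 equiv), acetone, reflux
Reagents that add atoms: iodomethane, CI
Why: A simple Williamson ether synthesis fixes the ring A methoxy group next to the ring methyl without any regiochemical question.

**Step 9**
Reactants: 15 2-methoxy-1-methyl-4-(propan-2-yl)benzene
Product: 16 1-bromo-4-methoxy-5-methyl-2-(propan-2-yl)benzene
Conditions: NBS (1.02 equiv), MeCN, 0 °C → rt, dark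
Reagents that add atoms: N-bromosuccinimide, O=C1CCC(=O)N1Br
Why: Electrophilic aromatic bromination with NBS in MeCN is para-selective for anisoles, and the only ortho alternative is squeezed between the methoxy and isopropyl groups.

**Step 10**
Reactants: 16 1-bromo-4-methoxy-5-methyl-2-(propan-2-yl)benzene
Product: 19 4-methoxy-5-methyl-2-(propan-2-yl)phenol, via aryllithium 17 (not isolated), via dimethyl arylboronate 18 (not isolated)
Conditions: n-BuLi (1.1 equiv), THF, −78 °C; B(OMe)3 (1.5 equiv), −78 °C → rt; AcOH, 30% aq H2O2, 0 °C → rt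
Reagents that add atoms: hydrogen peroxide, OO; n-butyllithium, [Li]CCCC (lithium of 17 only); trimethyl borate, COB(OC)OC (boron and methoxy groups of 18 only)
Why: Bromine–lithium exchange, borylation and oxidative 1,2-aryl migration (boronate oxidation) replace Br by OH at exactly the same carbon.

**Step 11**
Reactants: 19 4-methoxy-5-methyl-2-(propan-2-yl)phenol; 13 3-chloro-2-methyl-5-(propan-2-yl)cyclohexa-2,5-diene-1,4-dione
Product: 20 3-[4-methoxy-5-methyl-2-(propan-2-yl)phenoxy]-2-methyl-5-(propan-2-yl)cyclohexa-2,5-diene-1,4-dione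
Conditions: 13 (1.1 equiv), K2CO3 (1.5 equiv), dry DMF, 0 °C → rt, argon
Reagents that add atoms: none
Why: The phenoxide adds to the chlorine-bearing quinone carbon and chloride leaves (oxa-Michael addition–elimination), while the only other open position is shielded by the isopropyl group and addition there is reversible.

**Step 12**
Reactants: 20 3-[4-methoxy-5-methyl-2-(propan-2-yl)phenoxy]-2-methyl-5-(propan-2-yl)cyclohexa-2,5-diene-1,4-dione
Product: 21 2-[4-methoxy-5-methyl-2-(propan-2-yl)phenoxy]-3-methyl-6-(propan-2-yl)benzene-1,4-diol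
Conditions: Na2S2O4 (3 equiv), THF/H2O, rt, argon; used at once
Reagents that add atoms: none
Why: Dithionite reduction of a quinone to its hydroquinone is fast and leaves the aryl ethers untouched.

**Step 13**
Reactants: 21 2-[4-methoxy-5-methyl-2-(propan-2-yl)phenoxy]-3-methyl-6-(propan-2-yl)benzene-1,4-diol
Product: 22 2-[4-methoxy-5-methyl-2-(propan-2-yl)phenoxy]-3-methyl-6-(propan-2-yl)-4-{[tri(propan-2-yl)silyl]oxy}phenol
Conditions: TIPSCl (1.05 equiv), imidazole (2.2 equiv), DMF, 0 °C → rt, argon
Reagents that add atoms: chlorotri(propan-2-yl)silane, CC(C)[Si](Cl)(C(C)C)C(C)C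
Why: In this sterically controlled silylation the bulky chlorosilane reaches only the OH flanked by CH3 and H, because the other OH is buried between the isopropyl and aryloxy groups.

**Step 14**
Reactants: 22 2-[4-methoxy-5-methyl-2-(propan-2-yl)phenoxy]-3-methyl-6-(propan-2-yl)-4-{[tri(propan-2-yl)silyl]oxy}phenol
Product: 23 {4-(benzyloxy)-3-[4-methoxy-5-methyl-2-(propan-2-yl)phenoxy]-2-methyl-5-(propan-2-yl)phenoxy}tri(propan-2-yl)silane
Conditions: BnBr (1.3 equiv), K2CO3 (2 equiv), DMF, 40 °C
Reagents that add atoms: benzyl bromide, BrCc1ccccc1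
Why: A Williamson ether synthesis with the small and reactive benzyl bromide still alkylates the crowded phenoxide, and the aryl TIPS ether survives dry carbonate.

**Step 15**
Reactants: 23 {4-(benzyloxy)-3-[4-methoxy-5-methyl-2-(propan-2-yl)phenoxy]-2-methyl-5-(propan-2-yl)phenoxy}tri(propan-2-yl)silane
Product: 24 4-(benzyloxy)-3-[4-methoxy-5-methyl-2-(propan-2-yl)phenoxy]-2-methyl-5-(propan-2-yl)phenol
Conditions: Bu4NF (1.1 equiv), THF, 0 °C; then 1 M HCl
Reagents that add atoms: none
Why: Fluoride-induced desilylation, driven by the strong Si–F bond, frees only the silylated phenol.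

**Step 16**
Reactants: 24 4-(benzyloxy)-3-[4-methoxy-5-methyl-2-(propan-2-yl)phenoxy]-2-methyl-5-(propan-2-yl)phenol
Product: 25 1-(benzyloxy)-4-methoxy-2-[4-methoxy-5-methyl-2-(propan-2-yl)phenoxy]-3-methyl-6-(propan-2-yl)benzene
Conditions: MeI (2 equiv), K2CO3 (2 equiv), acetone, reflux
Reagents that add atoms: iodomethane, CI
Why: A Williamson ether synthesis on the single free phenol places the ring B methoxy group unambiguously.

**Step 17**
Reactants: 25 1-(benzyloxy)-4-methoxy-2-[4-methoxy-5-methyl-2-(propan-2-yl)phenoxy]-3-methyl-6-(propan-2-yl)benzene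
Product: 26 4-methoxy-2-[4-methoxy-5-methyl-2-(propan-2-yl)phenoxy]-3-methyl-6-(propan-2-yl)phenol
Conditions: H2 (1 atm), 10% Pd/C, EtOAc/EtOH, rt
Reagents that add atoms: none
Why: Catalytic hydrogenolysis cleaves only the benzylic C–O bond and leaves the diaryl ether and methyl ethers intact.

**Step 18**
Reactants: 26 4-methoxy-2-[4-methoxy-5-methyl-2-(propan-2-yl)phenoxy]-3-methyl-6-(propan-2-yl)phenol; 13 3-chloro-2-methyl-5-(propan-2-yl)cyclohexa-2,5-diene-1,4-dione
Product: 27 3-{4-methoxy-2-[4-methoxy-5-methyl-2-(propan-2-yl)phenoxy]-3-methyl-6-(propan-2-yl)phenoxy}-2-methyl-5-(propan-2-yl)cyclohexa-2,5-diene-1,4-dione (target; achiral)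
Conditions: 13 (1.3 equiv), Cs2CO3 (1.3 equiv), dry DMF, 0 °C → rt (40 °C if slow), argon
Reagents that add atoms: none
Why: This is the same oxa-Michael addition–elimination as in step 11, with the loosely paired caesium phenoxide offsetting the steric crowding and irreversible chloride loss fixing the oxygen next to the quinone methyl.

**Compound list**
1 | (E)-5-methylhex-3-en-2-one | CC(=O)/C=C/C(C)C | starting material
2 | dimethyl malonate | COC(=O)CC(=O)OC | starting material
3 | dimethyl 2-(2-methyl-5-oxohexan-3-yl)propanedioate (racemic) | CC(=O)CC(C(C)C)C(C(=O)OC)C(=O)OC | intermediate (not isolated)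
4 | methyl 2-hydroxy-4-oxo-6-(propan-2-yl)cyclohex-2-ene-1-carboxylate (racemic, enol tautomer) | COC(=O)C1C(C(C)C)CC(=O)C=C1O | intermediate
5 | methyl 2,4-dihydroxy-6-(propan-2-yl)benzoate | COC(=O)c1c(O)cc(O)cc1C(C)C | intermediate (not isolated)
6 | 2,4-dihydroxy-6-(propan-2-yl)benzoic acid | OC(=O)c1c(O)cc(O)cc1C(C)C | intermediate (not isolated)
7 | 5-(propan-2-yl)benzene-1,3-diol | CC(C)c1cc(O)cc(O)c1 | intermediate
8 | 1,3-dimethoxy-5-(propan-2-yl)benzene | COc1cc(OC)cc(C(C)C)c1 | intermediate
9 | [2,6-dimethoxy-4-(propan-2-yl)phenyl]lithium | [Li]c1c(OC)cc(C(C)C)cc1OC | intermediate (not isolated)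
10 | 1,3-dimethoxy-2-methyl-5-(propan-2-yl)benzene | COc1cc(C(C)C)cc(OC)c1C | intermediate
11 | 2-methyl-5-(propan-2-yl)benzene-1,3-diol | Cc1c(O)cc(C(C)C)cc1O | intermediate
12 | 3-hydroxy-2-methyl-5-(propan-2-yl)cyclohexa-2,5-diene-1,4-dione | CC1=C(O)C(=O)C(C(C)C)=CC1=O | intermediate
13 | 3-chloro-2-methyl-5-(propan-2-yl)cyclohexa-2,5-diene-1,4-dione | CC1=C(Cl)C(=O)C(C(C)C)=CC1=O | intermediate
14 | carvacrol, 2-methyl-5-(propan-2-yl)phenol | Cc1ccc(C(C)C)cc1O | starting material
15 | 2-methoxy-1-methyl-4-(propan-2-yl)benzene | COc1cc(C(C)C)ccc1C | intermediate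
16 | 1-bromo-4-methoxy-5-methyl-2-(propan-2-yl)benzene | COc1cc(C(C)C)c(Br)cc1C | intermediate
17 | [4-methoxy-5-methyl-2-(propan-2-yl)phenyl]lithium | COc1cc(C(C)C)c([Li])cc1C | intermediate (not isolated)
18 | dimethyl [4-methoxy-5-methyl-2-(propan-2-yl)phenyl]boronate | COc1cc(C(C)C)c(B(OC)OC)cc1C | intermediate (not isolated)
19 | 4-methoxy-5-methyl-2-(propan-2-yl)phenol | COc1cc(C(C)C)c(O)cc1C | intermediate
20 | 3-[4-methoxy-5-methyl-2-(propan-2-yl)phenoxy]-2-methyl-5-(propan-2-yl)cyclohexa-2,5-diene-1,4-dione | COc1cc(C(C)C)c(OC2=C(C)C(=O)C=C(C(C)C)C2=O)cc1C | intermediate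
21 | 2-[4-methoxy-5-methyl-2-(propan-2-yl)phenoxy]-3-methyl-6-(propan-2-yl)benzene-1,4-diol | COc1cc(C(C)C)c(Oc2c(C)c(O)cc(C(C)C)c2O)cc1C | intermediate
22 | 2-[4-methoxy-5-methyl-2-(propan-2-yl)phenoxy]-3-methyl-6-(propan-2-yl)-4-{[tri(propan-2-yl)silyl]oxy}phenol | COc1cc(C(C)C)c(Oc2c(C)c(O[Si](C(C)C)(C(C)C)C(C)C)cc(C(C)C)c2O)cc1C | intermediate
23 | {4-(benzyloxy)-3-[4-methoxy-5-methyl-2-(propan-2-yl)phenoxy]-2-methyl-5-(propan-2-yl)phenoxy}tri(propan-2-yl)silane | COc1cc(C(C)C)c(Oc2c(C)c(O[Si](C(C)C)(C(C)C)C(C)C)cc(C(C)C)c2OCc3ccccc3)cc1C | intermediate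
24 | 4-(benzyloxy)-3-[4-methoxy-5-methyl-2-(propan-2-yl)phenoxy]-2-methyl-5-(propan-2-yl)phenol | COc1cc(C(C)C)c(Oc2c(C)c(O)cc(C(C)C)c2OCc3ccccc3)cc1C | intermediate
25 | 1-(benzyloxy)-4-methoxy-2-[4-methoxy-5-methyl-2-(propan-2-yl)phenoxy]-3-methyl-6-(propan-2-yl)benzene | COc1cc(C(C)C)c(Oc2c(C)c(OC)cc(C(C)C)c2OCc3ccccc3)cc1C | intermediate
26 | 4-methoxy-2-[4-methoxy-5-methyl-2-(propan-2-yl)phenoxy]-3-methyl-6-(propan-2-yl)phenol | COc1cc(C(C)C)c(Oc2c(C)c(OC)cc(C(C)C)c2O)cc1C | intermediate
27 | 3-{4-methoxy-2-[4-methoxy-5-methyl-2-(propan-2-yl)phenoxy]-3-methyl-6-(propan-2-yl)phenoxy}-2-methyl-5-(propan-2-yl)cyclohexa-2,5-diene-1,4-dione (CNP0335608.0, achiral) | COc1cc(C(C)C)c(Oc2c(C)c(OC)cc(C(C)C)c2OC2=C(C)C(=O)C=C(C(C)C)C2=O)cc1C | target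

**Total step count:** 18.
**Longest linear sequence:** 15 steps (steps 1–7, then 11–18). Steps 8–10 form a three-step side branch, and 13 is used twice.

**Three steps most likely to fail**

**Step 6 (11 to 12).** (KSO3)2NO varies in quality, and the electron-rich hydroxyquinone can be oxidised further. The fallback brings the new oxygen in by way of nitrogen instead of a radical oxidant, and it sets out from 11. C-nitrosation (NaNO2, aq HCl/EtOH, 0 °C; both free positions are equivalent) gives 2-methyl-4-nitroso-5-(propan-2-yl)benzene-1,3-diol F1. Reduction (Na2S2O4, aq NaOH, or H2, Pd/C) gives 4-amino-2-methyl-5-(propan-2-yl)benzene-1,3-diol F2. FeCl3 in dilute HCl then oxidises this p-aminophenol and hydrolyses off the nitrogen, which comes back to the route at 12.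

**Step 7 (12 to 13).** Activation of the ambident vinylogous acid could give some o-quinone chloride, and the HCl formed can add to the quinone. The fallback installs the chlorine before the ring is aromatic, and it sets out from 4.
- Saponification and decarboxylation (aq NaOH, then HCl, reflux) give 5-(propan-2-yl)cyclohexane-1,3-dione F3.
- C-alkylation (MeI, aq KOH, reflux) gives 2-methyl-5-(propan-2-yl)cyclohexane-1,3-dione F4.
- Treatment with (COCl)2 and cat. DMF in CH2Cl2 gives, because the dione is symmetric, only 3-chloro-2-methyl-5-(propan-2-yl)cyclohex-2-en-1-one F5.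
- Dehydrogenation of its kinetic enolate (LiN(i-Pr)2, THF, −78 °C, then N-tert-butylbenzenesulfinimidoyl chloride) and tautomerisation give 3-chloro-2-methyl-5-(propan-2-yl)phenol F6.
- O2 with Co(salen) in DMF oxidises the free para position, and the fallback comes back to the route at 13.

**Step 18 (26 + 13 to 27).** The nucleophile sits between an isopropyl and an aryloxy group, while 13 is base-sensitive and an oxidant, so the reaction cannot be forced by heating. The fallback forms the C–O bond at the cyclohexenone oxidation level, where the electrophile tolerates heat and base. It sets out from 26, which is heated with the chloroenone F5 (made from 4 as described above) and Cs2CO3 in DMF at 90 °C to give the 3-aryloxycyclohexenone F7. The same enolate dehydrogenation gives the ring C phenol F8. (KSO3)2NO then oxidises the para position of its only free phenol (rings A and B carry no OH), and the fallback comes back to the route at 27.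

**Further compounds**
F1 | step 6 | 2-methyl-4-nitroso-5-(propan-2-yl)benzene-1,3-diol | Cc1c(O)cc(C(C)C)c(N=O)c1O
F2 | step 6 | 4-amino-2-methyl-5-(propan-2-yl)benzene-1,3-diol | Cc1c(O)cc(C(C)C)c(N)c1O
F3 | step 7 | 5-(propan-2-yl)cyclohexane-1,3-dione | CC(C)C1CC(=O)CC(=O)C1
F4 | step 7 | 2-methyl-5-(propan-2-yl)cyclohexane-1,3-dione | CC1C(=O)CC(C(C)C)CC1=O
F5 | step 7 | 3-chloro-2-methyl-5-(propan-2-yl)cyclohex-2-en-1-one (racemic) | CC1=C(Cl)CC(C(C)C)CC1=O
F6 | step 7 | 3-chloro-2-methyl-5-(propan-2-yl)phenol | Cc1c(O)cc(C(C)C)cc1Cl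
F7 | step 18 | 3-{4-methoxy-2-[4-methoxy-5-methyl-2-(propan-2-yl)phenoxy]-3-methyl-6-(propan-2-yl)phenoxy}-2-methyl-5-(propan-2-yl)cyclohex-2-en-1-one (racemic) | COc1cc(C(C)C)c(Oc2c(C)c(OC)cc(C(C)C)c2OC3=C(C)C(=O)CC(C(C)C)C3)cc1C
F8 | step 18 | 3-{4-methoxy-2-[4-methoxy-5-methyl-2-(propan-2-yl)phenoxy]-3-methyl-6-(propan-2-yl)phenoxy}-2-methyl-5-(propan-2-yl)phenol | COc1cc(C(C)C)c(Oc2c(C)c(OC)cc(C(C)C)c2Oc3cc(C(C)C)cc(O)c3C)cc1C
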